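## Retrosynthetic overview

1. Target 25 comes from the fully protected binaphthyl 24 by one global cleavage of two MOM and two isopropyl ethers; both methyl ethers stay.
2. The biaryl bond (C5 of half A to C4 of half B) is made by Negishi coupling of two protected bromonaphthalenes, 10 (as the zinc reagent) and 21.
3. Each bromide comes from regioselective NBS bromination of a 1-MOM-protected 3-methyl-1-naphthol ether (9 and 20).
4. In each half the methyl-bearing ring is formed last, by anionic annulation of an ortho-methallyl N,N-diethylbenzamide (directed ortho metalation, methallylation, lithium amide cyclisation); the oxygenated benzene rings are bought.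
5. The benzamides come from 4-bromo-3-methoxyphenol (half A) and from 2-isopropoxyphenol by anionic ortho-Fries rearrangement (half B).

Assumption: the SMILES has no stereodescriptor and no stereocentre; the hindered biaryl axis is undefined, so the route delivers the compound as drawn, racemic at the axis.

## Route

Step 1
Reactants: 1 4-bromo-3-methoxyphenol
Product: 2 1-bromo-2-methoxy-4-(propan-2-yloxy)benzene
Conditions: 2-bromopropane, K2CO3, DMF, 60 °C
Reagents that add atoms: 2-bromopropane, CC(C)Br
Why: Williamson ether synthesis on the phenoxide; the aryl bromide is inert under these conditions.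

Step 2
Reactants: 2 1-bromo-2-methoxy-4-(propan-2-yloxy)benzene
Product: 4 N,N-diethyl-2-methoxy-4-(propan-2-yloxy)benzamide, via aryllithium 3 (not isolated)
Conditions: n-butyllithium, THF, −78 °C; then N,N-diethylcarbamoyl chloride, −78 °C → rt
Reagents that add atoms: N,N-diethylcarbamoyl chloride, CCN(CC)C(Cl)=O
Why: Bromine–lithium exchange followed by acylation of the aryllithium places the tertiary amide ortho to OMe and para to O-isopropyl, and the tertiary amide does not over-add.

Step 3
Reactants: 4 N,N-diethyl-2-methoxy-4-(propan-2-yloxy)benzamide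
Product: 7 N,N-diethyl-2-methoxy-6-(2-methylprop-2-en-1-yl)-4-(propan-2-yloxy)benzamide, via ortho-lithiated benzamide 5 (not isolated), via arylmagnesium bromide 6 (not isolated)
Conditions: sec-butyllithium, TMEDA, THF, −78 °C; MgBr2·OEt2, −78 → 0 °C; 3-bromo-2-methylprop-1-ene, 0 °C → rt
Reagents that add atoms: 3-bromo-2-methylprop-1-ene, C=C(C)CBr
Why: Directed ortho metalation by the tertiary amide occurs at C6, its only free ortho site (the C3 site between the ethers is shielded by the isopropoxy group), and the Grignard formed by transmetalation undergoes clean allylic substitution.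

Step 4
Reactants: 7 N,N-diethyl-2-methoxy-6-(2-methylprop-2-en-1-yl)-4-(propan-2-yloxy)benzamide
Product: 9 8-methoxy-1-(methoxymethoxy)-3-methyl-6-(propan-2-yloxy)naphthalene, via lithium naphthalen-1-olate 8 (not isolated)
Conditions: lithium diisopropylamide (2.2 equiv), THF, 0 °C → rt; then MOMCl, 0 °C → rt
Reagents that add atoms: chloromethyl methyl ether, COCCl
Why: Anionic annulation of an ortho-allyl benzamide: the benzylic-allylic anion attacks the amide carbonyl through its terminal carbon, diethylamide is lost, the dienone enolises to the 3-methyl-1-naphtholate, and this is O-alkylated in the same flask.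

Step 5
Reactants: 9 8-methoxy-1-(methoxymethoxy)-3-methyl-6-(propan-2-yloxy)naphthalene
Product: 10 5-bromo-8-methoxy-1-(methoxymethoxy)-3-methyl-6-(propan-2-yloxy)naphthalene
Conditions: NBS (1.0 equiv), MeCN, −20 → 0 °C, dark
Reagents that add atoms: N-bromosuccinimide, O=C1CCC(=O)N1Br
Why: Electrophilic aromatic bromination goes to C5, the alpha position that is ortho to the 6-alkoxy and para to the 8-methoxy group, which is more activated than C4 (one alkoxy donor) or the flanked beta position C7.

Step 6
Reactants: 11 2-(propan-2-yloxy)phenol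
Product: 12 2-(propan-2-yloxy)phenyl N,N-diethylcarbamate
Conditions: N,N-diethylcarbamoyl chloride, K2CO3, MeCN, reflux
Reagents that add atoms: N,N-diethylcarbamoyl chloride, CCN(CC)C(Cl)=O
Why: O-carbamoylation of the phenoxide installs the strongest ortho-directing group for the next step.

Step 7
Reactants: 12 2-(propan-2-yloxy)phenyl N,N-diethylcarbamate
Product: 15 N,N-diethyl-2-methoxy-3-(propan-2-yloxy)benzamide, via ortho-lithiated carbamate 13 (not isolated), via lithium phenolate 14 (not isolated)
Conditions: sec-butyllithium, TMEDA, THF, −78 °C → rt; then MeI, DMF, rt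
Reagents that add atoms: iodomethane, CI
Why: Carbamate-directed ortho-lithiation at the only free ortho site, then anionic ortho-Fries rearrangement (1,3 O-to-C carbamoyl shift), gives the salicylamide phenolate, which is O-methylated in situ, so the amide/OMe/O-isopropyl sequence is fixed unambiguously.

Step 8
Reactants: 15 N,N-diethyl-2-methoxy-3-(propan-2-yloxy)benzamide
Product: 18 N,N-diethyl-2-methoxy-6-(2-methylprop-2-en-1-yl)-3-(propan-2-yloxy)benzamide, via ortho-lithiated benzamide 16 (not isolated), via arylmagnesium bromide 17 (not isolated)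
Conditions: sec-butyllithium, TMEDA, THF, −78 °C; MgBr2·OEt2, −78 → 0 °C; 3-bromo-2-methylprop-1-ene, 0 °C → rt
Reagents that add atoms: 3-bromo-2-methylprop-1-ene, C=C(C)CBr
Why: Directed ortho metalation at C6, the only position ortho to the amide, followed by transmetalation to magnesium and allylic substitution.

Step 9
Reactants: 18 N,N-diethyl-2-methoxy-6-(2-methylprop-2-en-1-yl)-3-(propan-2-yloxy)benzamide
Product: 20 8-methoxy-1-(methoxymethoxy)-3-methyl-7-(propan-2-yloxy)naphthalene, via lithium naphthalen-1-olate 19 (not isolated)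
Conditions: lithium diisopropylamide (2.2 equiv), THF, 0 °C → rt; then MOMCl, 0 °C → rt
Reagents that add atoms: chloromethyl methyl ether, COCCl
Why: The same anionic ortho-allyl benzamide annulation as in step 4 builds the methyl-bearing ring with the new oxygen peri to the methoxy group, and the naphtholate is trapped as its MOM ether.

Step 10
Reactants: 20 8-methoxy-1-(methoxymethoxy)-3-methyl-7-(propan-2-yloxy)naphthalene
Product: 21 4-bromo-8-methoxy-1-(methoxymethoxy)-3-methyl-7-(propan-2-yloxy)naphthalene
Conditions: NBS (1.0 equiv), MeCN, −20 → 0 °C, dark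
Reagents that add atoms: N-bromosuccinimide, O=C1CCC(=O)N1Br
Why: Electrophilic aromatic bromination of an aryl ether in MeCN is para-selective, so it goes to C4 (para to the 1-alkoxy group, ortho to methyl); the 8-methoxy group is flanked on both sides, twisted out of conjugation, and directs only weakly to C5.

Step 11
Reactants: 10 5-bromo-8-methoxy-1-(methoxymethoxy)-3-methyl-6-(propan-2-yloxy)naphthalene; 21 4-bromo-8-methoxy-1-(methoxymethoxy)-3-methyl-7-(propan-2-yloxy)naphthalene
Product: 24 4,5'-dimethoxy-4',5-bis(methoxymethoxy)-2',7-dimethyl-2,6'-bis(propan-2-yloxy)-1,1'-binaphthalene, via aryllithium 22 (not isolated), via arylzinc chloride 23 (not isolated)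
Conditions: 10 (1.3 equiv), tert-butyllithium (2 equiv), THF, −78 °C; ZnCl2, −78 °C → rt; then 21, Pd2(dba)3 (2 mol %), RuPhos (8 mol %), THF, 70 °C
Reagents that add atoms: none
Why: Negishi cross-coupling with a bulky dialkylbiarylphosphine on zerovalent palladium tolerates the doubly ortho-substituted partners; the new axis is the only stereogenic element and forms without control, as both atropisomers.

Step 12
Reactants: 24 4,5'-dimethoxy-4',5-bis(methoxymethoxy)-2',7-dimethyl-2,6'-bis(propan-2-yloxy)-1,1'-binaphthalene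
Product: 25 4,5'-dimethoxy-2',7-dimethyl-[1,1'-binaphthalene]-2,4',5,6'-tetrol (target)
Conditions: BCl3 (10 equiv), CH2Cl2, −78 → 0 °C; MeOH quench, −78 °C → rt
Reagents that add atoms: none
Why: Lewis acid ether cleavage: MOM acetals and secondary isopropyl ethers ionise far faster than methyl ethers at or below 0 °C, so all four hydroxyls are freed while both methoxy groups survive.

## Compound list

1 | 4-bromo-3-methoxyphenol | COc1cc(O)ccc1Br | starting material
2 | 1-bromo-2-methoxy-4-(propan-2-yloxy)benzene | COc1cc(OC(C)C)ccc1Br | intermediate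
3 | [2-methoxy-4-(propan-2-yloxy)phenyl]lithium | COc1cc(OC(C)C)ccc1[Li] | intermediate
4 | N,N-diethyl-2-methoxy-4-(propan-2-yloxy)benzamide | CCN(CC)C(=O)c1ccc(OC(C)C)cc1OC | intermediate
5 | [2-(diethylcarbamoyl)-3-methoxy-5-(propan-2-yloxy)phenyl]lithium | CCN(CC)C(=O)c1c([Li])cc(OC(C)C)cc1OC | intermediate
6 | [2-(diethylcarbamoyl)-3-methoxy-5-(propan-2-yloxy)phenyl]magnesium bromide | CCN(CC)C(=O)c1c([Mg]Br)cc(OC(C)C)cc1OC | intermediate
7 | N,N-diethyl-2-methoxy-6-(2-methylprop-2-en-1-yl)-4-(propan-2-yloxy)benzamide | CCN(CC)C(=O)c1c(CC(C)=C)cc(OC(C)C)cc1OC | intermediate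
8 | lithium 8-methoxy-3-methyl-6-(propan-2-yloxy)naphthalen-1-olate | [Li]Oc1cc(C)cc2cc(OC(C)C)cc(OC)c12 | intermediate
9 | 8-methoxy-1-(methoxymethoxy)-3-methyl-6-(propan-2-yloxy)naphthalene | COCOc1cc(C)cc2cc(OC(C)C)cc(OC)c12 | intermediate
10 | 5-bromo-8-methoxy-1-(methoxymethoxy)-3-methyl-6-(propan-2-yloxy)naphthalene | COCOc1cc(C)cc2c(Br)c(OC(C)C)cc(OC)c12 | intermediate
11 | 2-(propan-2-yloxy)phenol | CC(C)Oc1ccccc1O | starting material
12 | 2-(propan-2-yloxy)phenyl N,N-diethylcarbamate | CCN(CC)C(=O)Oc1ccccc1OC(C)C | intermediate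
13 | [2-(diethylcarbamoyloxy)-3-(propan-2-yloxy)phenyl]lithium | CCN(CC)C(=O)Oc1c([Li])cccc1OC(C)C | intermediate
14 | lithium 2-(diethylcarbamoyl)-6-(propan-2-yloxy)phenolate | CCN(CC)C(=O)c1cccc(OC(C)C)c1O[Li] | intermediate
15 | N,N-diethyl-2-methoxy-3-(propan-2-yloxy)benzamide | CCN(CC)C(=O)c1cccc(OC(C)C)c1OC | intermediate
16 | [2-(diethylcarbamoyl)-3-methoxy-4-(propan-2-yloxy)phenyl]lithium | CCN(CC)C(=O)c1c([Li])ccc(OC(C)C)c1OC | intermediate
17 | [2-(diethylcarbamoyl)-3-methoxy-4-(propan-2-yloxy)phenyl]magnesium bromide | CCN(CC)C(=O)c1c([Mg]Br)ccc(OC(C)C)c1OC | intermediate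
18 | N,N-diethyl-2-methoxy-6-(2-methylprop-2-en-1-yl)-3-(propan-2-yloxy)benzamide | CCN(CC)C(=O)c1c(CC(C)=C)ccc(OC(C)C)c1OC | intermediate
19 | lithium 8-methoxy-3-methyl-7-(propan-2-yloxy)naphthalen-1-olate | [Li]Oc1cc(C)cc2ccc(OC(C)C)c(OC)c12 | intermediate
20 | 8-methoxy-1-(methoxymethoxy)-3-methyl-7-(propan-2-yloxy)naphthalene | COCOc1cc(C)cc2ccc(OC(C)C)c(OC)c12 | intermediate
21 | 4-bromo-8-methoxy-1-(methoxymethoxy)-3-methyl-7-(propan-2-yloxy)naphthalene | COCOc1cc(C)c(Br)c2ccc(OC(C)C)c(OC)c12 | intermediate
22 | [4-methoxy-5-(methoxymethoxy)-7-methyl-2-(propan-2-yloxy)naphthalen-1-yl]lithium | COCOc1cc(C)cc2c([Li])c(OC(C)C)cc(OC)c12 | intermediate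
23 | chloro[4-methoxy-5-(methoxymethoxy)-7-methyl-2-(propan-2-yloxy)naphthalen-1-yl]zinc | COCOc1cc(C)cc2c([Zn]Cl)c(OC(C)C)cc(OC)c12 | intermediate
24 | 4,5'-dimethoxy-4',5-bis(methoxymethoxy)-2',7-dimethyl-2,6'-bis(propan-2-yloxy)-1,1'-binaphthalene (no stereocentre, axis racemic) | COc1cc(OC(C)C)c(-c2c(C)cc(OCOC)c3c(OC)c(OC(C)C)ccc23)c2cc(C)cc(OCOC)c12 | intermediate
25 | 4,5'-dimethoxy-2',7-dimethyl-[1,1'-binaphthalene]-2,4',5,6'-tetrol (no stereocentre, axis as in the given SMILES, undefined) | COc1cc(O)c(-c2c(C)cc(O)c3c(OC)c(O)ccc23)c2cc(C)cc(O)c12 | target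

## Totals and risks

Total step count: 12. Longest linear sequence: 7 (steps 1–5, 11, 12, or equally steps 6–10, 11, 12).

The three steps most likely to fail:

**Step 11, the hindered Negishi coupling.** Both partners carry an ortho substituent and a peri hydrogen, so transmetalation or reductive elimination may stall, or homocoupling and protodemetalation may take over. The fallback sets out from 10. Tert-butyllithium in THF at −78 °C, then 2-isopropoxy-4,4,5,5-tetramethyl-1,3,2-dioxaborolane, gives the isolable pinacol boronate 2-[4-methoxy-5-(methoxymethoxy)-7-methyl-2-(propan-2-yloxy)naphthalen-1-yl]-4,4,5,5-tetramethyl-1,3,2-dioxaborolane F1. F1 is joined to 21 by Suzuki–Miyaura coupling (Pd(OAc)2, SPhos, K3PO4, toluene/H2O, 100 °C), and the fallback comes back to the route at 24.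

**Step 10, the site of bromination of 20.** Some attack at C5 (para to the 8-methoxy group) or C2 could compete with C4. The fallback sets out from 18. The cyclisation with lithium diisopropylamide is run as before but quenched with aqueous NH4Cl, giving the free naphthol 8-methoxy-3-methyl-7-(propan-2-yloxy)naphthalen-1-ol F2. Its free hydroxyl is a much stronger para director than any ether in the molecule, so tetrabutylammonium tribromide (CH2Cl2/MeOH, 0 °C) should give 4-bromo-8-methoxy-3-methyl-7-(propan-2-yloxy)naphthalen-1-ol F3. NaH and MOMCl in DMF then bring the fallback back to the route at 21.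

**Step 12, the global BCl3 cleavage.** The 8-methoxy group of half B sits between two boron-bound oxygens and could be demethylated by chelation, and the electron-rich tetrol could be alkylated by the cations released. The fallback sets out from 10 and 21 and moves the Lewis acid step to the monomers, where over-cleaved material can be separated; the last step then needs only mild protic acid.
- BCl3 (CH2Cl2, −78 → 0 °C, MeOH quench) converts 10 into 5-bromo-8-methoxy-3-methylnaphthalene-1,6-diol F4, and NaH with MOMCl in DMF gives 5-bromo-8-methoxy-1,6-bis(methoxymethoxy)-3-methylnaphthalene F5.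
- The same two operations convert 21 into 4-bromo-8-methoxy-3-methylnaphthalene-1,7-diol F6 and then 4-bromo-8-methoxy-1,7-bis(methoxymethoxy)-3-methylnaphthalene F7.
- F5 is turned into its zinc reagent and coupled with F7 under the conditions of step 11, giving 4,5'-dimethoxy-2,4',5,6'-tetrakis(methoxymethoxy)-2',7-dimethyl-1,1'-binaphthalene F8.
- HCl in MeOH at rt removes the four MOM groups, and the fallback comes back to the route at 25.

Further compounds

F1 | step 11 | 2-[4-methoxy-5-(methoxymethoxy)-7-methyl-2-(propan-2-yloxy)naphthalen-1-yl]-4,4,5,5-tetramethyl-1,3,2-dioxaborolane | COCOc1cc(C)cc2c(B3OC(C)(C)C(C)(C)O3)c(OC(C)C)cc(OC)c12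
F2 | step 10 | 8-methoxy-3-methyl-7-(propan-2-yloxy)naphthalen-1-ol | Oc1cc(C)cc2ccc(OC(C)C)c(OC)c12
F3 | step 10 | 4-bromo-8-methoxy-3-methyl-7-(propan-2-yloxy)naphthalen-1-ol | Oc1cc(C)c(Br)c2ccc(OC(C)C)c(OC)c12
F4 | step 12 | 5-bromo-8-methoxy-3-methylnaphthalene-1,6-diol | Oc1cc(C)cc2c(Br)c(O)cc(OC)c12
F5 | step 12 | 5-bromo-8-methoxy-1,6-bis(methoxymethoxy)-3-methylnaphthalene | COCOc1cc(C)cc2c(Br)c(OCOC)cc(OC)c12
F6 | step 12 | 4-bromo-8-methoxy-3-methylnaphthalene-1,7-diol | Oc1cc(C)c(Br)c2ccc(O)c(OC)c12
F7 | step 12 | 4-bromo-8-methoxy-1,7-bis(methoxymethoxy)-3-methylnaphthalene | COCOc1cc(C)c(Br)c2ccc(OCOC)c(OC)c12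
F8 | step 12 | 4,5'-dimethoxy-2,4',5,6'-tetrakis(methoxymethoxy)-2',7-dimethyl-1,1'-binaphthalene | COc1cc(OCOC)c(-c2c(C)cc(OCOC)c3c(OC)c(OCOC)ccc23)c2cc(C)cc(OCOC)c12
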